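With germacrane locants, the target is a 3(2H)-furanone whose ether oxygen bridges C3 and C10 of the ten-membered carbocycle and so closes a nine-membered oxa ring (O, C3 to C10). C10 is bonded to this oxygen and is alpha to the C1 ketone, which makes it the carbon of an oxonium ylide. The precursor is a 3-methyleneoxocane (eight-membered ether, lactone already fused) that carries a diazoethyl ketone at C3. Copper catalysis gives the bicyclic ylide, and its [2,3]-shift moves the allyl unit from oxygen to C10: one operation forms the furanone ring, the C9–C10 bond, the quaternary centre and the carbocycle, and expands the oxocane to the oxonane.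

Key step: step 15

Remarks on the chemistry:
- Locants C1–C15 are the germacrane locants of the target and are kept for all intermediates.
- Aldehyde 1 is taken as a catalogue compound (otherwise two steps from propane-1,3-diol).
- The (S,S)-ProPhenol ligand is assumed to direct the alkynylzinc to the Si face of aldehyde 7; if the sense is the opposite, the (R,R)-ligand is used.

Step 1
Reactants: 1 3-[(4-methoxybenzyl)oxy]propanal
Product: 3 anti-homoallylic alcohol (3R,4S), via borinate ester 2 (not isolated)
Conditions: trans-but-2-ene, KOtBu, n-BuLi, THF, −78 to −45 °C; (−)-Ipc2BOMe, −78 °C; BF3·OEt2; then 1, −78 °C; NaOH, H2O2, 0 °C to rt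
Reagents that add atoms: (E)-crotyldiisopinocampheylborane (made in the flask) C/C=C/CB([C@@H]1C[C@@H]2C[C@H]([C@H]1C)C2(C)C)[C@@H]1C[C@@H]2C[C@H]([C@H]1C)C2(C)C
Why: Brown crotylboration through a closed chair transition state; the E-crotyl geometry gives the 3,4-anti pair and the isopinocampheyl groups of the (+)-α-pinene series direct the allyl unit to the Si face of the aldehyde, which sets C3 (R) and C4 (S).

Step 2
Reactants: 3 anti-homoallylic alcohol
Product: 4 TBS ether
Conditions: TBSCl, imidazole, DMF, rt
Reagents that add atoms: tert-butyldimethylsilyl chloride CC(C)(C)[Si](C)(C)Cl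
Why: Silylation masks the C3 hydroxyl, which would otherwise be oxidised in step 4 or form a lactol with the C6 aldehyde.

Step 3
Reactants: 4 TBS ether
Product: 6 primary alcohol, via alkyl-9-BBN adduct 5 (not isolated)
Conditions: 9-BBN, THF, 0 °C to rt; then NaOH, H2O2, 0 °C
Reagents that add atoms: hydrogen peroxide OO
Why: Anti-Markovnikov hydroboration–oxidation with the bulky 9-BBN puts the hydroxyl on the terminal carbon (the future C6) and touches neither ether.

Step 4
Reactants: 6 primary alcohol
Product: 7 aldehyde
Conditions: Dess–Martin periodinane, NaHCO3, CH2Cl2, 0 °C to rt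
Reagents that add atoms: none
Why: Dess–Martin oxidation under buffered conditions gives the aldehyde; its α-carbon is a CH2, so no stereocentre is at risk.

Step 5
Reactants: 7 aldehyde
Product: 8 γ-hydroxy ynoate
Conditions: methyl propiolate, Me2Zn, (S,S)-ProPhenol (20 mol%), Ph3PO (40 mol%), toluene, 4 °C
Reagents that add atoms: methyl propiolate C#CC(=O)OC
Why: Zinc–ProPhenol-catalysed asymmetric alkynylation of an aldehyde; the ligand-bound dinuclear zinc alkynylide adds to the Si face and sets C6 (R) under reagent control, independent of the remote C4 centre.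

Step 6
Reactants: 8 γ-hydroxy ynoate
Product: 10 butenolide, via Z-hydroxy enoate 9 (not isolated)
Conditions: H2 (1 atm), Pd/CaCO3 poisoned with Pb(OAc)2 (Lindlar catalyst), quinoline, EtOAc, rt; then PPTS (cat.), toluene, 40 °C
Reagents that add atoms: none
Why: Lindlar semihydrogenation gives the Z-enoate, whose cis geometry lets the C6 hydroxyl lactonise onto the ester without touching C6.

Step 7
Reactants: 10 butenolide
Product: 12 β-isopropenyl lactone, via silyl ketene acetal 11 (not isolated)
Conditions: isopropenylmagnesium bromide, CuBr·SMe2 (10 mol%), TMSCl, THF, −78 °C; then sat. aq. NH4Cl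
Reagents that add atoms: isopropenylmagnesium bromide CC(=C)[Mg]Br
Why: Copper-catalysed, TMSCl-accelerated conjugate addition occurs anti to the C6 side chain of the butenolide and sets C7 trans to C6; aqueous work-up hydrolyses the silyl ketene acetal.

Step 8
Reactants: 12 β-isopropenyl lactone
Product: 13 α-methyl lactone
Conditions: LDA, THF, −78 °C; MeI, −78 to −40 °C
Reagents that add atoms: iodomethane CI
Why: Lactone enolate alkylation; methyl iodide approaches anti to the neighbouring isopropenyl group and sets C11 trans to C7, which is also the thermodynamically preferred all-trans lactone.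

Step 9
Reactants: 13 α-methyl lactone
Product: 14 allylic chloride
Conditions: N-chlorosuccinimide, PhSeCl (10 mol%), CH2Cl2, rt
Reagents that add atoms: N-chlorosuccinimide O=C1CCC(=O)N1Cl
Why: Selenium-catalysed ene-type allylic chlorination turns the isopropenyl group into the 2-(chloromethyl)vinyl unit with double-bond transposition; the only alkene reacts and the anisyl ring is not attacked by this soft electrophile.

Step 10
Reactants: 14 allylic chloride
Product: 15 hydroxy allylic chloride
Conditions: HF·pyridine, pyridine/THF, 0 °C to rt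
Reagents that add atoms: none
Why: Buffered fluoride desilylation frees the C3 hydroxyl; the PMB ether, the lactone and the allylic chloride are inert.

Step 11
Reactants: 15 hydroxy allylic chloride
Product: 16 methyleneoxocane lactone
Conditions: NaH, Bu4NI (cat.), THF, 0.002 M (syringe-pump addition), 0 to 45 °C
Reagents that add atoms: none
Why: Intramolecular Williamson etherification (8-exo-tet displacement at the primary allylic carbon, iodide catalysis) at high dilution closes the eight-membered ether; the trans-fused lactone and the sp2 carbon lower transannular strain, no stereocentre is touched, and no silyl group is present to migrate.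

Step 12
Reactants: 16 methyleneoxocane lactone
Product: 17 methyleneoxocane alcohol
Conditions: DDQ, CH2Cl2/pH 7 buffer, 0 °C to rt
Reagents that add atoms: none
Why: Oxidative PMB cleavage by hydride abstraction from the electron-rich benzylic position; the allyl ether and the 1,1-disubstituted alkene react far more slowly.

Step 13
Reactants: 17 methyleneoxocane alcohol
Product: 18 methyleneoxocane acid
Conditions: TEMPO (cat.), PhI(OAc)2, MeCN/H2O 1:1, rt
Reagents that add atoms: water O
Why: Oxoammonium oxidation takes the primary alcohol through the aldehyde hydrate to the acid and tolerates the alkene, the ether and the lactone.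

Step 14
Reactants: 18 methyleneoxocane acid
Product: 20 diazoethyl ketone, via acid chloride 19 (not isolated)
Conditions: (COCl)2, DMF (cat.), CH2Cl2, 0 °C to rt, evaporate; then diazoethane (3 equiv, Et2O, freshly made from N-ethyl-N-nitrosourea and KOH), −20 to 0 °C
Reagents that add atoms: diazoethane CC=[N+]=[N-]
Why: Acylation of a diazoalkane by an acid chloride (Arndt–Eistert-type diazoketone synthesis); a second equivalent of diazoethane takes up the HCl.

Step 15
Reactants: 20 diazoethyl ketone
Product: 22 bridged tetrahydrofuranone, via oxonium ylide 21 (not isolated)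
Conditions: Cu(hfacac)2 (copper bis(hexafluoroacetylacetonate), 5 mol%), CH2Cl2, reflux, slow addition of 20
Reagents that add atoms: none
Why: Loss of N2 gives a copper carbenoid at C10, which the oxocane oxygen captures to form the fused five-membered oxonium ylide 21; a [2,3]-sigmatropic shift through a five-centre envelope (C10–O–CH2–C8=CH2) then breaks the O–CH2 bond and joins C10 to the former exocyclic methylene carbon, now C9. The closest known reaction type is the copper- or rhodium-catalysed oxonium ylide formation/[2,3]-rearrangement of diazoketone-tethered cyclic allylic ethers to oxygen-bridged medium rings, and the one-atom outcome also corresponds to the [1,2]-Stevens ring expansion of bicyclic oxonium ylides; because the 2-substituted allyl unit has two CH2 termini, both pathways give the same product. Ring closures: the 3-oxotetrahydrofuran ring closes by bonding of the ether oxygen to the carbenoid carbon (five-membered cyclic ylide), the ten-membered carbocycle closes by the C9–C10 bond of the sigmatropic step, and the eight-membered oxocane becomes the nine-membered oxonane by net insertion of C10 between oxygen and the allyl unit. The only new stereocentre, quaternary C10, is controlled by C3: the six-atom bridge C4–C9 can span the five-membered ring only cis, so the allyl unit is delivered to the face of C10 syn to C4, which gives 10R with the methyl group exo. The step needs ylide formation to outrun 1,2-hydride shift from the carbenoid methyl group and C–H insertion at C4–H; the ether oxygen held in a five-membered relationship to the carbenoid, the electrophilic copper catalyst and slow addition are expected to secure this.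

Step 16
Reactants: 22 bridged tetrahydrofuranone
Product: 23 silyl enol ether
Conditions: TMSOTf, Et3N, CH2Cl2, 0 °C
Reagents that add atoms: trimethylsilyl triflate C[Si](C)(C)OS(=O)(=O)C(F)(F)F
Why: Soft enolisation can only go toward C2 because C10 is quaternary, and the lactone is not silylated under these conditions.

Step 17
Reactants: 23 silyl enol ether
Product: 24 bridged 3(2H)-furanone
Conditions: Pd(OAc)2 (1.1 equiv), MeCN, rt
Reagents that add atoms: none
Why: Saegusa–Ito oxidation; the palladium enolate at C2 loses H3 by syn β-hydride elimination on the face away from the carbon bridge and gives the C2=C3 vinylogous ester.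

Step 18
Reactants: 24 bridged 3(2H)-furanone
Product: 26 C8 ketone, via diol 25 (not isolated)
Conditions: OsO4 (2 mol%), NaIO4, THF/pH 7 phosphate buffer, 0 °C to rt
Reagents that add atoms: osmium tetroxide O=[Os](=O)(=O)=O; sodium periodate (terminal oxygen source) [Na+].[O-]I(=O)(=O)=O
Why: Lemieux–Johnson oxidation; OsO4 prefers the electron-rich 1,1-disubstituted alkene over the electron-poor, trisubstituted bridgehead vinylogous ester, and the neutral buffer avoids β-elimination of the C10 oxygen from the new ketone.

Step 19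
Reactants: 26 C8 ketone
Product: 27 C8 alcohol (8S)
Conditions: (R)-2-methyl-CBS-oxazaborolidine, catecholborane, toluene, −78 °C
Reagents that add atoms: none
Why: Corey–Bakshi–Shibata reduction; the (R)-oxazaborolidine distinguishes the branched C7 flank from the C9 methylene and should deliver hydride to give the 8S alcohol under non-basic conditions, while the vinylogous ester carbonyl and the lactone are far less reactive.

Step 20
Reactants: 27 C8 alcohol
Product: 28 target
Conditions: (E)-2-methylbut-2-enoyl chloride, pyridine, DMAP (cat.), CH2Cl2, 0 °C to rt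
Reagents that add atoms: (E)-2-methylbut-2-enoyl chloride C/C=C(\C)C(=O)Cl
Why: DMAP-catalysed acylation esterifies the C8 hydroxyl with retention; pyridine as the weak base avoids ketene formation and the stable E (tiglate) geometry is kept.

Compound list

1 | 3-[(4-methoxybenzyl)oxy]propanal | O=CCCOCc1ccc(OC)cc1 | starting material
2 | diisopinocampheylborinate of alcohol 3 (boron on the C3 oxygen) | B([C@@H]1C[C@@H]2C[C@H]([C@H]1C)C2(C)C)([C@@H]1C[C@@H]2C[C@H]([C@H]1C)C2(C)C)O[C@H](CCOCc1ccc(OC)cc1)[C@@H](C)C=C | intermediate (not isolated)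
3 | (3R,4S)-1-[(4-methoxybenzyl)oxy]-4-methylhex-5-en-3-ol (3,4-anti) | O[C@H](CCOCc1ccc(OC)cc1)[C@@H](C)C=C | intermediate
4 | (3R,4S)-3-[(tert-butyldimethylsilyl)oxy]-1-[(4-methoxybenzyl)oxy]-4-methylhex-5-ene | CC(C)(C)[Si](C)(C)O[C@H](CCOCc1ccc(OC)cc1)[C@@H](C)C=C | intermediate
5 | B-alkyl-9-borabicyclo[3.3.1]nonane from 4 (boron on the terminal carbon, the future C6) | CC(C)(C)[Si](C)(C)O[C@H](CCOCc1ccc(OC)cc1)[C@@H](C)CCB1C2CCCC1CCC2 | intermediate (not isolated)
6 | (3S,4R)-4-[(tert-butyldimethylsilyl)oxy]-6-[(4-methoxybenzyl)oxy]-3-methylhexan-1-ol | CC(C)(C)[Si](C)(C)O[C@H](CCOCc1ccc(OC)cc1)[C@@H](C)CCO | intermediate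
7 | (3S,4R)-4-[(tert-butyldimethylsilyl)oxy]-6-[(4-methoxybenzyl)oxy]-3-methylhexanal | CC(C)(C)[Si](C)(C)O[C@H](CCOCc1ccc(OC)cc1)[C@@H](C)CC=O | intermediate
8 | methyl (4R,6S,7R)-7-[(tert-butyldimethylsilyl)oxy]-4-hydroxy-9-[(4-methoxybenzyl)oxy]-6-methylnon-2-ynoate | CC(C)(C)[Si](C)(C)O[C@H](CCOCc1ccc(OC)cc1)[C@@H](C)C[C@@H](O)C#CC(=O)OC | intermediate
9 | methyl (2Z,4R,6S,7R)-7-[(tert-butyldimethylsilyl)oxy]-4-hydroxy-9-[(4-methoxybenzyl)oxy]-6-methylnon-2-enoate | CC(C)(C)[Si](C)(C)O[C@H](CCOCc1ccc(OC)cc1)[C@@H](C)C[C@@H](O)/C=C\C(=O)OC | intermediate (not isolated)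
10 | (5R)-5-[(2S,3R)-3-[(tert-butyldimethylsilyl)oxy]-5-[(4-methoxybenzyl)oxy]-2-methylpentyl]furan-2(5H)-one | CC(C)(C)[Si](C)(C)O[C@H](CCOCc1ccc(OC)cc1)[C@@H](C)C[C@H]1OC(=O)C=C1 | intermediate
11 | trimethylsilyl ketene acetal of lactone 12 (2-trimethylsilyloxy-4,5-dihydrofuran, 4,5-trans) | CC(C)(C)[Si](C)(C)O[C@H](CCOCc1ccc(OC)cc1)[C@@H](C)C[C@H]1OC(O[Si](C)(C)C)=C[C@@H]1C(C)=C | intermediate (not isolated)
12 | (4R,5R)-5-[(2S,3R)-3-[(tert-butyldimethylsilyl)oxy]-5-[(4-methoxybenzyl)oxy]-2-methylpentyl]-4-(prop-1-en-2-yl)dihydrofuran-2(3H)-one | CC(C)(C)[Si](C)(C)O[C@H](CCOCc1ccc(OC)cc1)[C@@H](C)C[C@H]1OC(=O)C[C@@H]1C(C)=C | intermediate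
13 | (3S,4R,5R)-5-[(2S,3R)-3-[(tert-butyldimethylsilyl)oxy]-5-[(4-methoxybenzyl)oxy]-2-methylpentyl]-3-methyl-4-(prop-1-en-2-yl)dihydrofuran-2(3H)-one (all-trans) | CC(C)(C)[Si](C)(C)O[C@H](CCOCc1ccc(OC)cc1)[C@@H](C)C[C@H]1OC(=O)[C@@H](C)[C@@H]1C(C)=C | intermediate
14 | (3S,4R,5R)-5-[(2S,3R)-3-[(tert-butyldimethylsilyl)oxy]-5-[(4-methoxybenzyl)oxy]-2-methylpentyl]-4-(3-chloroprop-1-en-2-yl)-3-methyldihydrofuran-2(3H)-one | CC(C)(C)[Si](C)(C)O[C@H](CCOCc1ccc(OC)cc1)[C@@H](C)C[C@H]1OC(=O)[C@@H](C)[C@@H]1C(=C)CCl | intermediate
15 | (3S,4R,5R)-4-(3-chloroprop-1-en-2-yl)-5-[(2S,3R)-3-hydroxy-5-[(4-methoxybenzyl)oxy]-2-methylpentyl]-3-methyldihydrofuran-2(3H)-one | O[C@H](CCOCc1ccc(OC)cc1)[C@@H](C)C[C@H]1OC(=O)[C@@H](C)[C@@H]1C(=C)CCl | intermediate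
16 | (3R,4S,6R,7R,11S)-3-methyleneoxocane lactone: eight-membered ether O–CH2–C8(=CH2)–C7–C6–C5H2–C4(CH3)–C3, trans-fused at C6–C7 to the 11-methyl γ-lactone, CH2CH2OPMB on C3 | C=C1CO[C@H](CCOCc2ccc(OC)cc2)[C@@H](C)C[C@H]2OC(=O)[C@@H](C)[C@H]12 | intermediate
17 | the same bicycle with CH2CH2OH on C3 | C=C1CO[C@H](CCO)[C@@H](C)C[C@H]2OC(=O)[C@@H](C)[C@H]12 | intermediate
18 | the same bicycle with CH2CO2H on C3 | C=C1CO[C@H](CC(=O)O)[C@@H](C)C[C@H]2OC(=O)[C@@H](C)[C@H]12 | intermediate
19 | acid chloride of 18 | C=C1CO[C@H](CC(=O)Cl)[C@@H](C)C[C@H]2OC(=O)[C@@H](C)[C@H]12 | intermediate (not isolated)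
20 | the same bicycle with CH2–C(=O)–C(=N2)–CH3 on C3 (diazoethyl ketone) | C=C1CO[C@H](CC(=O)C(C)=[N+]=[N-])[C@@H](C)C[C@H]2OC(=O)[C@@H](C)[C@H]12 | intermediate
21 | bicyclic oxonium ylide (oxygen bonded to C3, to the ring CH2 and to C10; carbanion at C10) | C=C1C[O+]2[C@H](CC(=O)[C-]2C)[C@@H](C)C[C@H]2OC(=O)[C@@H](C)[C@H]12 | intermediate (not isolated)
22 | (3R,4S,6R,7R,10R,11S)-3,10-epoxy-8-methylidene-1-oxogermacran-12,6-olide | C=C1C[C@@]2(C)O[C@H](CC2=O)[C@@H](C)C[C@H]2OC(=O)[C@@H](C)[C@H]12 | intermediate
23 | C1 trimethylsilyl enol ether of 22 (C1=C2) | C=C1C[C@@]2(C)O[C@H](C=C2O[Si](C)(C)C)[C@@H](C)C[C@H]2OC(=O)[C@@H](C)[C@H]12 | intermediate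
24 | (4S,6R,7R,10R,11S)-3,10-epoxy-8-methylidene-1-oxogermacr-2-en-12,6-olide | C=C1C[C@@]2(C)OC(=CC2=O)[C@@H](C)C[C@H]2OC(=O)[C@@H](C)[C@H]12 | intermediate
25 | 8-hydroxy-8-(hydroxymethyl) diol from 24 (C8 configuration not defined) | OCC1(O)C[C@@]2(C)OC(=CC2=O)[C@@H](C)C[C@H]2OC(=O)[C@@H](C)[C@H]12 | intermediate (not isolated)
26 | (4S,6R,7S,10R,11S)-3,10-epoxy-1,8-dioxogermacr-2-en-12,6-olide | O=C1C[C@@]2(C)OC(=CC2=O)[C@@H](C)C[C@H]2OC(=O)[C@@H](C)[C@H]12 | intermediate
27 | (4S,6R,7R,8S,10R,11S)-3,10-epoxy-8-hydroxy-1-oxogermacr-2-en-12,6-olide | O[C@H]1C[C@@]2(C)OC(=CC2=O)[C@@H](C)C[C@H]2OC(=O)[C@@H](C)[C@H]12 | intermediate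
28 | (4S,6R,7S,8S,10R,11S)-3,10-epoxy-8-[(E)-2-methylbut-2-enoyloxy]-1-oxogermacr-2-en-12,6-olide | C/C=C(\C)C(=O)O[C@H]1C[C@@]2(C)OC(=CC2=O)[C@@H](C)C[C@H]2OC(=O)[C@@H](C)[C@H]12 | target

Total step count: 20. Longest linear sequence: 20 steps (from 1).

Steps most likely to fail

1. Step 15. The copper carbenoid may undergo 1,2-hydride shift from its methyl group (to a vinyl ketone) or insert into C4–H faster than it is captured by the ether oxygen. The fallback removes the β-hydrogens from the carbenoid and adds the C10 methyl group last. It sets out from acid 18: oxalyl chloride and then diazomethane give the terminal diazoketone F1. The same Cu(hfacac)2-catalysed ylide formation and sigmatropic ring expansion, well established for CHN2 ketones, should give the C10–H bridged ketone F2. Kinetic enolisation toward the C2 methylene (LDA, TMSCl, −78 °C) gives the silyl enol ether F3, and Saegusa–Ito oxidation gives the C10–H furanone F4. Deprotonation at C10 (LiHMDS, THF, −78 °C), the only acidic site besides the lactone, and methyl iodide, which can approach only the face opposite the C4–C9 bridge, return the route at compound 24.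

2. Step 11. Intermolecular etherification to oligomers, or attack of the alkoxide on the lactone, may compete with closure of the eight-membered ring. The fallback replaces alkoxide displacement by Tsuji–Trost allylic substitution under near-neutral conditions. It sets out from 15: Et2Zn (0.55 equiv) forms the zinc alkoxide and Pd(PPh3)4 (10 mol%, zerovalent palladium) ionises the allylic chloride to a 2-substituted π-allyl complex whose two CH2 termini are equivalent, so C–O bond formation at either end returns the route at compound 16. No new isolable compound arises (F0).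

3. Step 19. The medium-ring conformation may override the catalyst and give poor facial selectivity at C8, and the β-alkoxy ketone may eliminate if any base is present. The fallback sets out from 26: a substrate-controlled Luche reduction (NaBH4, CeCl3·7H2O, MeOH, −78 °C) is run instead. If it gives the 8R alcohol F5, Mitsunobu esterification with tiglic acid (PPh3, DIAD, toluene, 0 °C) inverts C8 and returns the route directly at compound 28.

Further compounds

F1 | step 15 | terminal diazoketone (CH2–C(=O)–CH=N2 on C3 of the methyleneoxocane lactone) | C=C1CO[C@H](CC(=O)C=[N+]=[N-])[C@@H](C)C[C@H]2OC(=O)[C@@H](C)[C@H]12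
F2 | step 15 | (3R,4S,6R,7R,10R,11S)-3,10-epoxy-8-methylidene-14-nor-1-oxogermacran-12,6-olide (C10–H bridged ketone) | C=C1C[C@H]2O[C@H](CC2=O)[C@@H](C)C[C@H]2OC(=O)[C@@H](C)[C@H]12
F3 | step 15 | C1 trimethylsilyl enol ether of F2 (C1=C2) | C=C1C[C@H]2O[C@H](C=C2O[Si](C)(C)C)[C@@H](C)C[C@H]2OC(=O)[C@@H](C)[C@H]12
F4 | step 15 | C10–H 3(2H)-furanone (24 without the C10 methyl group) | C=C1C[C@H]2OC(=CC2=O)[C@@H](C)C[C@H]2OC(=O)[C@@H](C)[C@H]12
F0 | step 11 | none | none
F5 | step 19 | (8R)-epimer of alcohol 27 | O[C@@H]1C[C@@]2(C)OC(=CC2=O)[C@@H](C)C[C@H]2OC(=O)[C@@H](C)[C@H]12
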